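Over 57 min at one constant temperature, the north run starts with product already in it, so the first thing to settle is what sets its rate. Write S for substrate, R for coupling partner and P for product.

the same everywhere: free catalyst 0.00800 M

| run | substrate | coupling partner | product | time |
|---|---|---|---|---|
| north-west | 0.400 M | 0.480 M |  |  |
| west | 0.160 M | 0.240 M |  |  |
| north-east | 0.600 M | 0.480 M |  |  |
| north | 0.400 M | 0.480 M | 0.120 M | 57 min |

| run | time / min | [product] / M |
|---|---|---|
| north-west run | 11 | 0.0509 |
| north-west run | 23 | 0.0962 |
| north-west run | 34 | 0.1314 |
| north-west run | 46 | 0.1602 |
| north-west run | 57 | 0.1846 |
| west run | 11 | 0.0119 |
| west run | 23 | 0.0251 |
| west run | 34 | 0.0362 |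
| west run | 46 | 0.0470 |
| west run | 57 | 0.0516 |
| north-east run | 11 | 0.0686 |
| north-east run | 23 | 0.1294 |
| north-east run | 34 | 0.1734 |
| north-east run | 46 | 0.2133 |
| north-east run | 57 | 0.2443 |

(readings scatter by 0.001 M)

- Overall: substrate + coupling partner -> product, with free catalyst as catalyst.
- Constant volume, constant temperature.
- Readings of a species count what is bound in complexes too.
- An order is taken over about fifteen percent of the charge, up and down.
- A share of product counts the product that was charged too.

* how the opening rate goes with [substrate] round the charge of the north-west run: the exponent of the rate at two percent of substrate gone to product (one fixed amount of product, the same in the runs compared)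
* how the opening rate goes with [coupling partner] round the charge of the north-west run: the exponent of the rate at two percent of substrate gone to product
* the west run starts with 0.240 M less of substrate and of coupling partner than the north-west run, and with no product. Compared where both hold the same amount of substrate, once fifteen percent of what the west run was charged with has turned into product, is the west run faster, slower or alike (within a tenth)?
* product in the north run at 57 min, as a share of the substrate charged

The reckoning here builds the flask one process at a time. First comes the main step alone, with rate κ[S][R] and κ constant. The first interval of the north-west run gives:

κ = 0.0272 /M/min

Integrated to 57 min, this makes 0.177 M of product. With the charged product, that gives a share of 74.2 %.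

The second addition is that κ is not constant. Let Σ be [S]+[R], taken at the middle of a stretch. Up to 23 min, the north-east run gives κ = 0.0253 /M/min at Σ = 0.951 M. Up to 34 min, the west run gives 0.0338 /M/min at Σ = 0.364 M. So κ is lower at the larger sum. Take κ = A·c/(c+Σ), where the damping concentration c is the sum of substrate and coupling partner at which κ stands at half of its value A for a dilute flask:

c = 1.38 M, A = 0.0427 /M/min

This c is a reading, and it carries the scatter of the readings behind it. Both species sit in Σ, and on this form the exponents round the north-west charge are:

substrate: 0.823; coupling partner: 0.788

As the north-west run proceeds, Σ falls and on this form κ climbs, so the estimate with constant κ falls short. The north-west reading at 57 min, 0.1846 M, exceeds the first estimate.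

The last addition is product. Between 34 min and 57 min the north-east run holds about 0.209 M of it, more than the north run is charged with. Its κ there reads 0.0291 /M/min, and c gives 0.0289 /M/min. So κ in the north-east run reads as c expects with that much product present, and the north run should gain what the north-west run gained, for a share of 76.1 %. The west run lies 0.240 M below the north-west run in substrate and 0.240 M in coupling partner. At equal substrate the two hold equal Σ, so the reckoning expects them to be alike.

The forecast gives 0.72 and 1 for the exponents, alike for the west run and 76 % for the north run, reading the rate “with substrate saturating the catalyst and the coupling partner about first order”. It agrees with the reckoning here on the last two and differs on both exponents.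

The flask gives 75.9 %, with exponents 0.86 and 0.81, and the west run is alike, at a rate ratio of 1.0.

    2 free catalyst ⇌ catalyst dimer, settled at all times (124.0 /M)
    free catalyst + substrate + coupling partner → product + free catalyst (9.660 /M²/min)
    substrate + coupling partner → product (0.004656 /M/min)
    substrate + coupling partner ⇌ idle substrate-reagent adduct, settled at all times (0.8210 /M)

In the north run at 57 min, Σ stands at 0.513 M, so c puts κ at 0.0311 /M/min. For the north-east run against the north-west run, c, read in part from the north-east run, gives a rate ratio of 1.38 from the charges, and with both runs at the same amount of product made the flask gives 1.4.

The numbers in the tables are simulated on assumed constants; noise was put on by code.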